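All runs are simulated with constants of no real substance, and the scatter is random.

**A leftover.** Friday's last reading, at 4.00 h, puts 70.8 % of its X left over. I reckon from what is left, not from what is made.

| flask | G | X | E | Q | remark | time |
|---|---|---|---|---|---|---|
| Friday's | 0.050 M | 0.050 M | 55 µM | 2.5 mM | run made earlier |  |
| Monday's | 0.050 M | 0.050 M | 55 µM | 1.2 mM | run made earlier |  |
| Thursday's | 0.050 M | 0.050 M | 55 µM | 1.9 mM | run made earlier |  |
| Sunday's | 0.050 M | 0.025 M | 55 µM | 2.5 mM | run made earlier |  |
| maple | 0.050 M (fed, over 3.20 h) | 0.0500 M | 55 µM | 2.5 mM | all but G at the start; G goes in evenly over 3.20 h, the run ends at 4.0 h | 4.0 h |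
| birch | 0.050 M | 0.0500 M (fed, over 3.20 h) | 55 µM | 2.5 mM | all but X at the start; X goes in evenly over 3.20 h, the run ends at 4.0 h | 4.0 h |
| oak | 0.050 M | 0.0500 M | 55 µM | 2.5 mM | everything together in a closed stirred flask, run for 4.0 h | 4.0 h |
| alder | 0.050 M | 0.0500 M | 55 µM | 2.5 mM | one stirred flow tank at steady state, fed with the mixture as stated, mean residence time 4.0 h |  |

| run | time / h | L / % | J / % | G / % |
|---|---|---|---|---|
| Friday's | 1.00 | 65.6 | 21.2 | 12.8 |
| Friday's | 2.00 | 62.1 | 27.0 | 10.4 |
| Friday's | 3.00 | 60.3 | 29.9 | 9.2 |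
| Friday's | 4.00 | 61.1 | 29.2 | 8.5 |
| Monday's | 0.417 | 62.9 | 5.1 | 30.7 |
| Monday's | 0.833 | 72.4 | 13.2 | 15.2 |
| Monday's | 2.00 | 67.5 | 23.3 | 10.4 |
| Monday's | 5.00 | 59.9 | 29.5 | 7.5 |
| Thursday's | 1.33 | 67.6 | 23.1 | 11.9 |
| Thursday's | 2.50 | 62.0 | 28.2 | 11.2 |
| Thursday's | 4.00 | 62.3 | 30.3 | 10.0 |
| Thursday's | 5.00 | 61.3 | 30.0 | 7.9 |
| Sunday's | 0.667 | 72.5 | 8.4 | 19.7 |
| Sunday's | 1.50 | 73.7 | 15.2 | 12.4 |
| Sunday's | 3.00 | 71.0 | 16.8 | 11.1 |
| Sunday's | 5.00 | 72.9 | 15.8 | 10.4 |

(standard deviation of a reading: 1 percentage point)

- the stated concentrations are those of everything mixed, before any reaction; amounts are the same in each set-up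
- the feed brings no volume worth counting
- the earlier runs were made in a closed, stirred flask

- the set-up with the highest amount of L at the outlet or at the end, in percent of the G put in ("none" if the first two lie within 2 percentage points) (maple / birch / oak / alder / none)
- amount of L at the outlet or at the end, in percent of the G put in, maple
- amount of L at the outlet or at the end, in percent of the G put in, birch
- amount of L at the outlet or at the end, in percent of the G put in, oak
- amount of L at the outlet or at the end, in percent of the G put in, alder

**Main step.** I start with G ⇌ L by itself. Friday's last readings put G over L at r = 0.139. Read so, this step by itself gives L as 87.8 % of the G.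

**Adding X.** Next comes L + X ⇌ J. Friday's leftover reads cX = 0.0354 M. J divided by L and by cX reads 13.5 /M. I call this K the binding number; it is the equilibrium constant of this step. Sunday's run, charged with 0.025 M of X, reads 12.7 /M. The share of L is then 1/(1 + r + K·cX). With Friday's cX this gives 61.8 %, my number for oak, which has Friday's recipe.

**Feed and hold.** Maple and birch feed until 3.20 h, then stand for 0.800 h. Friday's J at 1.00 h stood 29.1 % short of its reading at 3.00 h. Over the hold I therefore take 37.2 % of any shortfall in J to remain. My estimate is that L in maple and birch ends above my oak number, by roughly that remainder of their lag in J. I do not reckon alder.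

**The forecast.** It gives maple 63.3 %, birch 62.9 %, oak 61.5 % and alder 60.5 %, with best none. Its oak stands against my 61.8 %. In its words: “All lie within about 2 points at the top, so best is none.”

**The result.** The flasks give maple 62.2 %, birch 61.9 %, oak 61.0 % and alder 59.8 %, so best is none.

    G + E ⇌ E + L (K = 6.70, k = 1000 /M/min)
    X + Q + L ⇌ Q + J (K = 14.0 /M, k = 89.0 /M²/min)

**What stands.** In maple at 4.00 h, the second step's relaxation half-life of 0.375 h is longer than the first step's 0.183 h, and it is short against the 4.0 h run. With maple's X left at 72 %, K and r give L as 61.5 %. The forecast's 63.3 % does not carry over to a flask like maple with 0.20 M of X, which is 4.00 equiv of X to G. There 84 % of the X is left, and K gives L as 29.4 %. That flask ends with L at 29.9 % and J at 64.8 %.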